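**Retrosynthetic overview**
1. Target ⇐ desilylation, O‑acetylation, C–B oxidation and a one‑carbon (CH2) insertion from secondary boronic ester 14; the acetoxymethyl carbon is added last.
2. Key step: the central C–C bond and the CH2OAc‑bearing stereocentre come from a reagent‑controlled lithiation–borylation (1,2‑metallate shift) of secondary boronic ester 7 with the (−)‑sparteine‑lithiated syringyl‑ethyl benzoate 13.
3. 7 ⇐ benzylic boronic ester 5 + (+)‑sparteine‑lithiated ethyl 2,4,6‑triisopropylbenzoate (sets the methyl stereocentre).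
4. 5 and 13 ⇐ 4‑bromo‑2‑methoxyphenol and 4‑bromo‑2,6‑dimethoxyphenol (ArLi + ClCH2Bpin; ArLi + ethylene oxide).
5. No rings are formed: the target is acyclic and both arenes are bought. This replaces the usual dibenzylbutyrolactone / enolate‑alkylation route with an iterative boronic ester "assembly line".

Assumption: (+)‑ and (−)‑sparteine, ethyl 2,4,6‑triisopropylbenzoate, ClCH2Bpin and both bromophenols are taken as commercial; TIPS protects both phenols throughout. Target descriptors: (2R,3S)‑2‑(4‑hydroxy‑3,5‑dimethoxybenzyl)‑4‑(4‑hydroxy‑3‑methoxyphenyl)‑3‑methylbutyl acetate.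

**Route**

Step 1
Reactants: 1, 4‑bromo‑2‑methoxyphenol; 2, chlorotriisopropylsilane (TIPSCl)
Product: 3, (4‑bromo‑2‑methoxyphenoxy)triisopropylsilane
Conditions: TIPSCl, imidazole, DMF, rt
Reagents that add atoms: TIPSCl (2), CC(C)[Si](Cl)(C(C)C)C(C)C
Why: Standard phenol silylation; the TIPS aryl ether tolerates the organolithium steps that follow.

Step 2
Reactants: 3; 4, 2‑(chloromethyl)‑4,4,5,5‑tetramethyl‑1,3,2‑dioxaborolane (ClCH2Bpin)
Product: 5, 2‑[3‑methoxy‑4‑(triisopropylsilyloxy)benzyl]‑4,4,5,5‑tetramethyl‑1,3,2‑dioxaborolane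
Conditions: n‑BuLi, THF, −78 °C; then 4, −78 °C → rt
Reagents that add atoms: ClCH2Bpin (4), ClCB1OC(C)(C)C(C)(C)O1
Why: Br/Li exchange, boronate formation and Matteson‑type 1,2‑aryl migration with chloride loss give the benzylic boronic ester in one pot.

Step 3
Reactants: 6, ethyl 2,4,6‑triisopropylbenzoate; 5
Product: 7, (S)‑2‑[1‑(3‑methoxy‑4‑triisopropylsilyloxyphenyl)propan‑2‑yl]‑4,4,5,5‑tetramethyl‑1,3,2‑dioxaborolane
Conditions: 6 (1.3 equiv), (+)‑sparteine, s‑BuLi, Et2O, −78 °C, 5 h; then 5, −78 °C, 1 h; then reflux (35 °C)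
Reagents that add atoms: ethyl 2,4,6‑triisopropylbenzoate (6), CCOC(=O)c1c(C(C)C)cc(C(C)C)cc1C(C)C (supplies the CH–CH3 unit)
Why: Hoppe–Beak asymmetric deprotonation followed by lithiation–borylation: (+)‑sparteine gives the (R)‑α‑lithio benzoate, boron is captured with retention, and the benzyl group migrates anti to the leaving benzoate (inversion) to give the (S)‑boronic ester (typically ≥95:5 er).

Step 4
Reactants: 8, 4‑bromo‑2,6‑dimethoxyphenol; 2, TIPSCl
Product: 9, (4‑bromo‑2,6‑dimethoxyphenoxy)triisopropylsilane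
Conditions: TIPSCl, imidazole, DMF, 40 °C
Reagents that add atoms: TIPSCl (2), CC(C)[Si](Cl)(C(C)C)C(C)C
Why: Silylation of the hindered phenol; with both ortho positions blocked by OMe, no ortho‑lithiation or silyl migration is possible later.

Step 5
Reactants: 9; 10, ethylene oxide
Product: 11, 2‑[3,5‑dimethoxy‑4‑(triisopropylsilyloxy)phenyl]ethan‑1‑ol
Conditions: n‑BuLi, THF, −78 °C; then ethylene oxide (THF solution), BF3·OEt2, −78 → 0 °C
Reagents that add atoms: ethylene oxide (10), C1CO1
Why: Br/Li exchange then Lewis‑acid‑assisted epoxide opening by the aryllithium gives the two‑carbon homologated alcohol.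

Step 6
Reactants: 11; 12, 2,4,6‑triisopropylbenzoic acid
Product: 13, 2‑[3,5‑dimethoxy‑4‑(triisopropylsilyloxy)phenyl]ethyl 2,4,6‑triisopropylbenzoate
Conditions: 12, PPh3, DIAD, THF, 0 °C → rt
Reagents that add atoms: 2,4,6‑triisopropylbenzoic acid (12), CC(C)c1cc(C(C)C)c(C(=O)O)c(C(C)C)c1
Why: Mitsunobu esterification of a primary alcohol installs the hindered benzoate, which serves as both directing group and leaving group.

Step 7 (key step)
Reactants: 13; 7
Product: 14, 2‑[(2R,3S)‑1‑(3,5‑dimethoxy‑4‑triisopropylsilyloxyphenyl)‑4‑(3‑methoxy‑4‑triisopropylsilyloxyphenyl)‑3‑methylbutan‑2‑yl]‑4,4,5,5‑tetramethyl‑1,3,2‑dioxaborolane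
Conditions: 13 (1.3 equiv), (−)‑sparteine, s‑BuLi, Et2O, −78 °C, 5 h; then 7 (1.0 equiv), −78 °C, 2 h; then reflux (35 °C), 12 h
Reagents that add atoms: none beyond reactants 13 and 7
Why: Lithiation–borylation (stereospecific 1,2‑metallate rearrangement): (−)‑sparteine gives the (S)‑α‑lithio benzoate by carbonyl‑directed α‑deprotonation, which is expected to outpace the undirected benzylic C–H of the electron‑rich arene. The secondary alkyl group of 7 then migrates with retention at its own carbon and inversion at the carbenoid carbon, setting the (R) C–B centre under reagent control. Most of the minor enantiomer of 7 ends up as a separable diastereomer, which raises the ee of 14.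

Step 8
Reactants: 14; 15, bromochloromethane
Product: 16, 2‑{(2R,3S)‑2‑[3,5‑dimethoxy‑4‑(triisopropylsilyloxy)benzyl]‑4‑[3‑methoxy‑4‑(triisopropylsilyloxy)phenyl]‑3‑methylbutyl}‑4,4,5,5‑tetramethyl‑1,3,2‑dioxaborolane
Conditions: BrCH2Cl (3 equiv), n‑BuLi (2.5 equiv), Et2O, −78 °C → rt
Reagents that add atoms: bromochloromethane (15), ClCBr
Why: Matteson homologation: ClCH2Li generated in situ forms the boronate, and the secondary alkyl group shifts with retention, inserting the CH2 that becomes the acetoxymethyl carbon.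

Step 9
Reactants: 16; 17, sodium perborate
Product: 18, (2R,3S)‑2‑[3,5‑dimethoxy‑4‑(triisopropylsilyloxy)benzyl]‑4‑[3‑methoxy‑4‑(triisopropylsilyloxy)phenyl]‑3‑methylbutan‑1‑ol
Conditions: NaBO3·4H2O, THF/H2O (1:1), rt
Reagents that add atoms: sodium perborate (17), [Na+].[Na+].O[B-]1(O)OO[B-](O)(O)OO1
Why: Mild oxidative C–B to C–O conversion at a primary carbon; perborate avoids the strong hydroxide that could cleave the aryl silyl ethers. Diastereomers from steps 3 and 7 are removed here by chromatography.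

Step 10
Reactants: 18; 19, acetic anhydride
Product: 20, (2R,3S)‑2‑[3,5‑dimethoxy‑4‑(triisopropylsilyloxy)benzyl]‑4‑[3‑methoxy‑4‑(triisopropylsilyloxy)phenyl]‑3‑methylbutyl acetate
Conditions: Ac2O, pyridine, DMAP (cat.), CH2Cl2, 0 °C → rt
Reagents that add atoms: acetic anhydride (19), CC(=O)OC(C)=O
Why: Acylation of the only free hydroxyl while both phenols remain silylated, so there is no chemoselectivity issue.

Step 11
Reactants: 20
Product: 21, (2R,3S)‑2‑(4‑hydroxy‑3,5‑dimethoxybenzyl)‑4‑(4‑hydroxy‑3‑methoxyphenyl)‑3‑methylbutyl acetate (target)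
Conditions: TBAF (2.5 equiv), AcOH (3 equiv), THF, 0 °C
Reagents that add atoms: none
Why: Fluoride cleaves the aryl Si–O bonds rapidly; AcOH buffering keeps the phenols protonated so the primary acetate is neither hydrolysed nor transferred, and no stereocentre is touched.

**Compound list**
1 | 4‑bromo‑2‑methoxyphenol | COc1cc(Br)ccc1O | starting material
2 | chlorotriisopropylsilane | CC(C)[Si](Cl)(C(C)C)C(C)C | starting material
3 | (4‑bromo‑2‑methoxyphenoxy)triisopropylsilane | COc1cc(Br)ccc1O[Si](C(C)C)(C(C)C)C(C)C | intermediate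
4 | 2‑(chloromethyl)‑4,4,5,5‑tetramethyl‑1,3,2‑dioxaborolane | ClCB1OC(C)(C)C(C)(C)O1 | starting material
5 | 2‑[3‑methoxy‑4‑(triisopropylsilyloxy)benzyl]‑pinacol boronate | COc1cc(CB2OC(C)(C)C(C)(C)O2)ccc1O[Si](C(C)C)(C(C)C)C(C)C | intermediate
6 | ethyl 2,4,6‑triisopropylbenzoate | CCOC(=O)c1c(C(C)C)cc(C(C)C)cc1C(C)C | starting material
7 | (S)‑2‑[1‑(3‑methoxy‑4‑triisopropylsilyloxyphenyl)propan‑2‑yl]‑pinacol boronate | COc1cc(C[C@H](C)B2OC(C)(C)C(C)(C)O2)ccc1O[Si](C(C)C)(C(C)C)C(C)C | intermediate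
8 | 4‑bromo‑2,6‑dimethoxyphenol | COc1cc(Br)cc(OC)c1O | starting material
9 | (4‑bromo‑2,6‑dimethoxyphenoxy)triisopropylsilane | COc1cc(Br)cc(OC)c1O[Si](C(C)C)(C(C)C)C(C)C | intermediate
10 | ethylene oxide | C1CO1 | starting material
11 | 2‑[3,5‑dimethoxy‑4‑(triisopropylsilyloxy)phenyl]ethan‑1‑ol | COc1cc(CCO)cc(OC)c1O[Si](C(C)C)(C(C)C)C(C)C | intermediate
12 | 2,4,6‑triisopropylbenzoic acid | CC(C)c1cc(C(C)C)c(C(=O)O)c(C(C)C)c1 | starting material
13 | 2‑[3,5‑dimethoxy‑4‑(triisopropylsilyloxy)phenyl]ethyl 2,4,6‑triisopropylbenzoate | COc1cc(CCOC(=O)c2c(C(C)C)cc(C(C)C)cc2C(C)C)cc(OC)c1O[Si](C(C)C)(C(C)C)C(C)C | intermediate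
14 | (2R,3S) secondary pinacol boronate (B on the future CH2OAc‑bearing carbon) | COc1cc(C[C@H](C)[C@H](B3OC(C)(C)C(C)(C)O3)Cc2cc(OC)c(O[Si](C(C)C)(C(C)C)C(C)C)c(OC)c2)ccc1O[Si](C(C)C)(C(C)C)C(C)C | intermediate
15 | bromochloromethane | ClCBr | starting material
16 | (2R,3S) homologated primary pinacol boronate | COc1cc(C[C@H](C)[C@H](CB3OC(C)(C)C(C)(C)O3)Cc2cc(OC)c(O[Si](C(C)C)(C(C)C)C(C)C)c(OC)c2)ccc1O[Si](C(C)C)(C(C)C)C(C)C | intermediate
17 | sodium perborate (tetrahydrate used) | [Na+].[Na+].O[B-]1(O)OO[B-](O)(O)OO1 | starting material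
18 | (2R,3S)‑bis‑TIPS primary alcohol | COc1cc(C[C@H](C)[C@H](CO)Cc2cc(OC)c(O[Si](C(C)C)(C(C)C)C(C)C)c(OC)c2)ccc1O[Si](C(C)C)(C(C)C)C(C)C | intermediate
19 | acetic anhydride | CC(=O)OC(C)=O | starting material
20 | (2R,3S)‑bis‑TIPS acetate | COc1cc(C[C@H](C)[C@H](COC(C)=O)Cc2cc(OC)c(O[Si](C(C)C)(C(C)C)C(C)C)c(OC)c2)ccc1O[Si](C(C)C)(C(C)C)C(C)C | intermediate
21 | (2R,3S)‑2‑(4‑hydroxy‑3,5‑dimethoxybenzyl)‑4‑(4‑hydroxy‑3‑methoxyphenyl)‑3‑methylbutyl acetate | COc1cc(C[C@H](C)[C@H](COC(C)=O)Cc2cc(OC)c(O)c(OC)c2)ccc1O | target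

**Totals**
Total steps: 11. Longest linear sequence: 8 (steps 1, 2, 3, 7, 8, 9, 10, 11; the other branch, 4, 5, 6, then 7–11, is also 8).

**Three steps most likely to fail, with fallbacks**
1. Step 7. The β‑aryl benzoate 13 may suffer competing benzylic deprotonation and elimination to the styrene, or the hindered boronic ester 7 may capture the carbenoid slowly. Fallback: reverse the roles. Convert 7 (ClCH2Li insertion, oxidation, Mitsunobu with 12) into (S)‑2‑methyl‑3‑arylpropyl 2,4,6‑triisopropylbenzoate, a γ‑aryl substrate of the well‑behaved class. Lithiate it with s‑BuLi/(+)‑sparteine and trap with the syringyl benzylic boronic ester (made from 9 as in step 2) to reach the same 14.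
2. Step 3. The er may be insufficient (about 96:4 is typical), or the electron‑rich benzylic boronate may be lost to protodeboronation. Fallback: make 7 from an alkene instead of a carbenoid, by Cu‑catalysed enantioselective Markovnikov hydroboration (chiral bisphosphine–Cu, B2pin2, MeOH) of O‑TIPS‑eugenol.
3. Step 8. CH2 insertion into the α,β‑branched secondary boronic ester may be incomplete. Fallback: Zweifel olefination of 14 (vinyllithium; I2, NaOMe) to the terminal alkene, then OsO4/NaIO4 cleavage and NaBH4 reduction to alcohol 18, with no boron homologation.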